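The flask is stirred at constant volume and temperature, holds partner from the start, and takes starting material in 4 equal portions, 80 min apart.

| flask | starting material | partner | remark | time |
|---|---|---|---|---|
| birch | 6.3 mM (in portions, 4) | 9.5 mM | run made earlier; portions every 80 min |  |
| ash | 38 mM (in portions, 4) | 9.5 mM | run made earlier; portions every 80 min |  |
| alpha | 5.0 mM (in portions, 4) | 9.50 mM | the portions of starting material follow each other after 80 min, the first at the start | 50 h |
| delta | 10 mM (in portions, 4) | 9.50 mM | the portions of starting material follow each other after 80 min, the first at the start | 50 h |
| gamma | 40 mM (in portions, 4) | 9.50 mM | the portions of starting material follow each other after 80 min, the first at the start | 50 h |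
| eta | 15 mM (in portions, 4) | 9.50 mM | the portions of starting material follow each other after 80 min, the first at the start | 50 h |

- birch (time / h: product / %): 4.00: 7.3; 8.00: 19.7; 15.0: 40.9; 25.0: 59.2; 48.0: 76.7
- ash (time / h: product / %): 4.00: 5.8; 8.00: 15.3; 15.0: 19.7; 25.0: 23.5; 48.0: 23.9

(readings scatter by 1 percentage point)

- steps that have been proposed: adduct -> decomposed reagent; adduct -> product; starting material + partner <-> adduct

1. ranking by amount of product, in percent of the starting material charged, from high to low, at 50 h (alpha / delta / gamma / eta)
2. the same order at 10 h (alpha / delta / gamma / eta)
3. the amount of product, in percent of the starting material charged of the flask you put first, at 50 h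
4. the amount of product, in percent of the starting material charged of the flask you put last, at 50 h

Ash reads 23.5 % at 25.0 h and 23.9 % at 48.0 h, a step smaller than the scatter of 1 percentage point, so I read ash as stopped. Its last reading is worth 9.08 mM of product from 9.5 mM of partner, the limiting reagent there. I call this amount the usable partner: the product this charge of partner yields with starting material in excess. For a flask with this charge of partner, it is a reading from ash, and divided by that flask's charge of starting material it gives the flask's ceiling in percent.

Gamma's ceiling is 22.7 %. Gamma is charged much like ash, and ash was flat by 25.0 h, so I commit to that figure at 50 h. Eta's ceiling is 60.5 % and delta's is 90.8 %, both above gamma's. Alpha's charge lies below the usable partner, so I expect no ceiling there. Birch reads 76.7 % at 48.0 h, and alpha has a smaller charge and runs a little longer, so I put alpha a little above birch. My order follows the ceilings: alpha, delta, eta, gamma. I keep it at 10 h, because at 8.00 h ash already reads lower than birch, 15.3 % against 19.7 %.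

The forecast gives alpha > delta > eta > gamma at 50 h and alpha > delta > eta > gamma at 10 h, with 80 % and 23 %, and says “percent yield tracks the partner remaining”.

The flasks give alpha > delta > eta > gamma at 50 h and alpha > delta > eta > gamma at 10 h, with alpha at 80.5 % and gamma at 22.7 %.

    adduct → decomposed reagent (k = 0.0530 /h)
    adduct → product (k = 1.10 /h)
    starting material + partner ⇌ adduct (K = 110 /M, k = 6.30 /M/h)

In gamma at 5.14 h, adduct goes on to product 21 times as fast as to decomposed reagent. In gamma at that moment, its fall back to starting material and partner runs at 0.050 of the rate at which it goes on. The ceiling I read from ash for gamma is 22.7 %; gamma holds 22.7 % of product at 50 h, with 0.013 % of its partner left and 76 % of its charged starting material still there, unbound. A neighbour of gamma with 24 mM of starting material has a ceiling of 37.8 %; at 50.0 h it gives 37.4 %, with 0.95 % of its partner left.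

All runs are calculated on assumed constants; noise was put on by code.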